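**Plan**
Retrosynthesis: the two ring-A bromines (ortho and para to the ring-A OH) come off first, then the ring-A OH is masked as OMe, then ring B is cut at C2–C3 and C1–C6.
This cut is possible because ring B holds the unbroken run C3(Br)–C4(H)–C5(Br)–C6(Br), which is the chain C5–C4–C3–C2 of 2,3,5-tribromothiophene. Next to it sits the oxygenated pair C1(OH)–C2(OAr), which is the carbonyl and α-carbon of an aryloxyacetate.
Forward: ring A is bought as guaiacol and its oxygen is alkylated at an sp3 carbon, which sets the future diaryl ether bond. The ester becomes a silyl ketene acetal and the thiophene becomes its 1,1-dioxide.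
Ring B, the only ring made, then forms in one operation: [4+2] addition, loss of SO2, loss of methanol and silyl. Demethylation and OH-directed dibromination of ring A finish the route.
Stereochemistry: the target has no stereogenic element, and the sp3 centres formed in the cycloaddition vanish on aromatisation.

Key step: step 4

Remark: the SMILES holds no stereocentre and no hindered axis, so the target is a single achiral compound and nothing has to be resolved. Ring B is numbered C1 (OH), C2 (OAr), C3 (Br), C4 (H), C5 (Br), C6 (Br).

Step 1
Reactants: 1 guaiacol (2-methoxyphenol); 2 methyl bromoacetate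
Product: 3 methyl (2-methoxyphenoxy)acetate
Conditions: K2CO3, acetone, reflux
Reagents that add atoms: none
Why: Williamson ether synthesis, in which the phenoxide of 1 displaces bromide from the unhindered, carbonyl-activated sp3 carbon of 2 (SN2), so the oxygen of the later diaryl ether is placed without any aryl–O coupling.

Step 2
Reactants: 3 methyl (2-methoxyphenoxy)acetate
Product: 5 (Z)-1-methoxy-2-(2-methoxyphenoxy)-1-(trimethylsilyloxy)ethene, via lithium ester enolate 4 (not isolated)
Conditions: LDA, THF, −78 °C; then TMSCl, −78 °C → rt; pentane, filtration, bulb-to-bulb distillation (amine-free)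
Reagents that add atoms: chlorotrimethylsilane, C[Si](C)(C)Cl
Why: Kinetic ester enolisation and O-silylation, as in the first stage of an Ireland–Claisen sequence on glycolate esters; lithium chelation by the aryloxy oxygen should favour the Z isomer, but the alkene geometry is erased in step 4 and is of no consequence.

Step 3
Reactants: 6 2,3,5-tribromothiophene
Product: 8 2,3,5-tribromothiophene 1,1-dioxide, via thiophene S-oxide 7 (not isolated)
Conditions: H2O2 (50% aq.), (CF3CO)2O, CH2Cl2–MeCN, 0 °C → rt
Reagents that add atoms: trifluoroperacetic acid, OOC(=O)C(F)(F)F (made in the flask from hydrogen peroxide, OO, and trifluoroacetic anhydride)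
Why: Peracid S-oxidation of a thiophene, for which trifluoroperacetic acid is electrophilic enough to oxidise halogen-deactivated sulfur twice, while the two α-bromines slow the self-dimerisation typical of unsubstituted thiophene dioxides.

Step 4
Reactants: 5 (Z)-1-methoxy-2-(2-methoxyphenoxy)-1-(trimethylsilyloxy)ethene; 8 2,3,5-tribromothiophene 1,1-dioxide
Product: 12 2,3,5-tribromo-6-(2-methoxyphenoxy)phenol, via bridged sulfone cycloadduct 9 (not isolated), via cyclohexadiene mixed ketal 10 (not isolated), via aryl trimethylsilyl ether 11 (not isolated)
Conditions: 5 (1.5 equiv), toluene, 0 → 60 °C, argon sweep; then 1 M HCl, THF, rt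
Reagents that add atoms: none
Why: Proposed new method: the sulfonyl group and three bromines make the non-aromatic diene of 8 very electron-poor and 5 is among the most electron-rich alkenes available, so an inverse-electron-demand, strongly asynchronous [4+2] addition is expected in which the nucleophilic CH(OAr) carbon bonds first to C5 of 8 (ring-B C2–C3) and the acetal carbon then closes on C2 of 8 (ring-B C1–C6). The closest known reaction type is the Diels–Alder addition of alkenes to tetrahalothiophene 1,1-dioxides with spontaneous cheletropic loss of SO2; a silyl ketene acetal as the 2π partner and the eliminative finish to a phenol have not been shown on this diene class. Ring B is closed as an intermolecular 4C + 2C cycloaddition giving the bridged sulfone 9, which extrudes SO2 to cyclohexadiene 10; in 10 C1 carries OMe and OSiMe3 but no hydrogen, so acid can only ionise C1–OMe to a silyloxy-stabilised arenium ion that sheds the C2 proton to give 11, the aryloxy group has no elimination partner, and the labile Si–O bond is hydrolysed in the same work-up. The sp3 centres of 9 and 10 arise as racemic endo/exo mixtures and are all erased on aromatisation, so none needs control. The selectivity that matters is orientation: C5 of 8 has only C4–H beside it whereas C2 is buttressed by the C3 bromine, π-donation from that bromine into C2=C3 shrinks the LUMO coefficient at C2, and external nucleophiles are known to enter 3-bromothiophene dioxides at C5, all of which steer the leading bond to C5. Should silanol leave in place of methanol, the error is repaired in step 5, which cleaves either ether.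

Step 5
Reactants: 12 2,3,5-tribromo-6-(2-methoxyphenoxy)phenol
Product: 14 2,3,5-tribromo-6-(2-hydroxyphenoxy)phenol, via bis(dibromoboryl) aryloxide 13 (not isolated)
Conditions: BBr3 (3 equiv), CH2Cl2, −78 °C → rt; then H2O
Reagents that add atoms: none
Why: Lewis-acid aryl methyl ether cleavage, in which BBr3 binds the methoxy oxygen and bromide attacks the methyl carbon (SN2); this is the standard demethylation of methoxylated polybromodiphenyl ethers and leaves the diaryl ether and the C–Br bonds alone.

Step 6
Reactants: 14 2,3,5-tribromo-6-(2-hydroxyphenoxy)phenol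
Product: 16 2,3,5-tribromo-6-(3,5-dibromo-2-hydroxyphenoxy)phenol (CNP0324535.0), via ring-A monobromide 15 (not isolated)
Conditions: Br2 (2.0 equiv), CH2Cl2–AcOH, 0 °C → rt
Reagents that add atoms: bromine, BrBr
Why: Electrophilic aromatic bromination, in which the free ring-A OH outranks the electron-poor aryloxy oxygen as director so that bromine enters para and then ortho to it, while the one open site of ring B (C4) is wedged between two bromines on a ring already carrying three deactivating halogens and should react far more slowly.

**Compound list**
1 | guaiacol (2-methoxyphenol) | COc1ccccc1O | starting material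
2 | methyl bromoacetate | COC(=O)CBr | starting material
3 | methyl (2-methoxyphenoxy)acetate | COC(=O)COc1ccccc1OC | intermediate
4 | lithium enolate of 3, OLi cis to OAr (not isolated) | CO/C(O[Li])=C/Oc1ccccc1OC | intermediate
5 | (Z)-1-methoxy-2-(2-methoxyphenoxy)-1-(trimethylsilyloxy)ethene | CO/C(O[Si](C)(C)C)=C/Oc1ccccc1OC | intermediate
6 | 2,3,5-tribromothiophene | Brc1cc(Br)c(Br)s1 | starting material
7 | 2,3,5-tribromothiophene 1-oxide (racemic at sulfur, not isolated) | O=S1C(Br)=CC(Br)=C1Br | intermediate
8 | 2,3,5-tribromothiophene 1,1-dioxide | O=S1(=O)C(Br)=CC(Br)=C1Br | intermediate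
9 | 1,3,4-tribromo-5-methoxy-6-(2-methoxyphenoxy)-5-(trimethylsilyloxy)-7-thiabicyclo[2.2.1]hept-2-ene 7,7-dioxide (racemic endo/exo mixture, no descriptors assigned, not isolated) | O=S1(=O)C2(Br)C=C(Br)C1(Br)C(OC)(O[Si](C)(C)C)C2Oc1ccccc1OC | intermediate
10 | 1,2,4-tribromo-6-methoxy-5-(2-methoxyphenoxy)-6-(trimethylsilyloxy)cyclohexa-1,3-diene (racemic diastereomer mixture, no descriptors assigned, not isolated) | COC1(O[Si](C)(C)C)C(Oc2ccccc2OC)C(Br)=CC(Br)=C1Br | intermediate
11 | [2,3,5-tribromo-6-(2-methoxyphenoxy)phenoxy]trimethylsilane (not isolated) | COc1ccccc1Oc1c(Br)cc(Br)c(Br)c1O[Si](C)(C)C | intermediate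
12 | 2,3,5-tribromo-6-(2-methoxyphenoxy)phenol | COc1ccccc1Oc1c(Br)cc(Br)c(Br)c1O | intermediate
13 | bis(dibromoboryl) derivative of 14, both phenol oxygens carrying BBr2 (idealised, not isolated) | BrB(Br)Oc1ccccc1Oc1c(Br)cc(Br)c(Br)c1OB(Br)Br | intermediate
14 | 2,3,5-tribromo-6-(2-hydroxyphenoxy)phenol | Oc1ccccc1Oc1c(Br)cc(Br)c(Br)c1O | intermediate
15 | 2,3,5-tribromo-6-(5-bromo-2-hydroxyphenoxy)phenol (not isolated) | Oc1ccc(Br)cc1Oc1c(Br)cc(Br)c(Br)c1O | intermediate
16 | 2,3,5-tribromo-6-(3,5-dibromo-2-hydroxyphenoxy)phenol (achiral) | Oc1c(Br)cc(Br)cc1Oc1c(Br)cc(Br)c(Br)c1O | target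

**Count**
Total steps: 6. Longest linear sequence: 5 steps (1, 2, 4, 5, 6). Step 3 is a one-step side branch.

**Steps most likely to fail**

Step 4 (key step).
- The addition may take the opposite orientation, because the inductive pull of the C3 bromine works against the steric and π-donor bias.
- The polar pathway may stop after the first bond and leak into sulfinate ring opening with loss of bromide, [2+2] closure or silyl transfer.
- Liberated SO2 may consume ketene acetal.

The fallback uses known chemistry and takes ring B from an arene instead of building it. It sets out from guaiacol 1 and returns at 12.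
- Commercial 1,2-dibromo-4-fluorobenzene is brominated (Br2, Fe) ortho to fluorine to 1,2,4-tribromo-5-fluorobenzene F1.
- F1 is deprotonated with LDA at −78 °C at the C–H flanked by F and Br and formylated with DMF to 2,3,5-tribromo-6-fluorobenzaldehyde F2.
- Nucleophilic aromatic substitution of the aldehyde-activated fluoride by 1 (K2CO3, DMF) should give 2,3,5-tribromo-6-(2-methoxyphenoxy)benzaldehyde F3.
- Baeyer–Villiger oxidation with mCPBA should give 2,3,5-tribromo-6-(2-methoxyphenoxy)phenyl formate F4.
- Methanolysis (K2CO3, MeOH) rejoins the route at 12.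

Step 3.
- Three bromines drain the sulfur lone pairs, so oxidation may stall.
- It may also halt at the S-oxide stage, where self-Diels–Alder dimerisation is fast.
- Forcing conditions invite ring degradation.

The fallback inverts the order of oxidation and α-bromination. It sets out from 6 and returns at 8.
- Double bromine–lithium exchange at the two α-positions of 6 (n-BuLi, THF, −78 °C) and a TMSCl quench should give 3-bromo-2,5-bis(trimethylsilyl)thiophene F5.
- Its more electron-rich and shielded sulfur is oxidised with mCPBA to 3-bromo-2,5-bis(trimethylsilyl)thiophene 1,1-dioxide F6.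
- Ipso-bromodesilylation of both C–Si bonds (Br2, AgBF4, CH2Cl2) rejoins the route at 8.

Step 6.
- In competition with the second ring-A bromination, bromine may enter ring B at C4, which is para to the free ring-B OH.
- Part of the reagent may be drawn to the positions directed by the aryloxy oxygen.

The fallback switches ring B off with a protecting group. It sets out from 12 and returns at 16.
- Mesylation of 12 (MsCl, Et3N, CH2Cl2) should give 2,3,5-tribromo-6-(2-methoxyphenoxy)phenyl methanesulfonate F7.
- BBr3 frees only the ring-A phenol to give 2,3,5-tribromo-6-(2-hydroxyphenoxy)phenyl methanesulfonate F8.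
- Two equivalents of Br2 then have a single activated ring to attack and should give 2,3,5-tribromo-6-(3,5-dibromo-2-hydroxyphenoxy)phenyl methanesulfonate F9.
- Sulfonate cleavage (NaOH, MeOH–THF, then acid) rejoins the route at 16.

**Further compounds**
F1 | step 4 | 1,2,4-tribromo-5-fluorobenzene | Fc1cc(Br)c(Br)cc1Br
F2 | step 4 | 2,3,5-tribromo-6-fluorobenzaldehyde | O=Cc1c(F)c(Br)cc(Br)c1Br
F3 | step 4 | 2,3,5-tribromo-6-(2-methoxyphenoxy)benzaldehyde | COc1ccccc1Oc1c(Br)cc(Br)c(Br)c1C=O
F4 | step 4 | 2,3,5-tribromo-6-(2-methoxyphenoxy)phenyl formate | COc1ccccc1Oc1c(Br)cc(Br)c(Br)c1OC=O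
F5 | step 3 | 3-bromo-2,5-bis(trimethylsilyl)thiophene | C[Si](C)(C)c1cc(Br)c(s1)[Si](C)(C)C
F6 | step 3 | 3-bromo-2,5-bis(trimethylsilyl)thiophene 1,1-dioxide | C[Si](C)(C)C1=CC(Br)=C([Si](C)(C)C)S1(=O)=O
F7 | step 6 | 2,3,5-tribromo-6-(2-methoxyphenoxy)phenyl methanesulfonate | COc1ccccc1Oc1c(Br)cc(Br)c(Br)c1OS(C)(=O)=O
F8 | step 6 | 2,3,5-tribromo-6-(2-hydroxyphenoxy)phenyl methanesulfonate | Oc1ccccc1Oc1c(Br)cc(Br)c(Br)c1OS(C)(=O)=O
F9 | step 6 | 2,3,5-tribromo-6-(3,5-dibromo-2-hydroxyphenoxy)phenyl methanesulfonate | Oc1c(Br)cc(Br)cc1Oc1c(Br)cc(Br)c(Br)c1OS(C)(=O)=O
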